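**Abbreviations:** prenyl = 3-methylbut-2-en-1-yl; MOM = methoxymethyl. Compound numbers are those of the steps below.

## Analysis of the target

Euchrestaflavanone A (15) is a flavanone: aromatic ring A (C4a to C8a) is fused to the dihydropyranone ring C (O1, C2, C3, C4), and ring B sits on C2. Ring A carries hydroxyls at C5 and C7 and a prenyl group at C8; ring B carries a 4'-hydroxyl and a 3'-prenyl group. The only stereocentre is C2 (S). It is benzylic, bonded to O1 and beta to the C4 carbonyl, so it is lost whenever ring C opens by retro-oxa-Michael reaction under base, heat or strong acid. Each trisubstituted alkene lies ortho to a phenol and can cyclise to a 2,2-dimethylchroman in strong acid, and the phloroglucinol-type ring A is easily oxidised and substituted at C6. The synthesis is hard for two reasons: C6 and C8 of a 5,7-dioxygenated flavanone are almost equivalent, so a late prenylation gives both isomers, and C2 must be set in one absolute sense and then kept away from ring-opening conditions. The strategy rests on reading O1, C8a, C4a and C4 as the phenol oxygen, two ring carbons and formyl carbon of a salicylaldehyde (a 4-alkoxy ortho-quinone methide heterodiene), and C2–C3 as the vinyl group of a ring B styrene. Read this way, the C4 oxygen is present from the start and each prenyl group is fixed on a monocyclic building block before ring C exists.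

## Retrosynthetic reasoning

**15 to 14.** The last cut removes three O–CH2 bonds of MOM ethers, leading back to 14. The phenols are masked until the end because free phenols ortho to prenyl groups would interfere with the ylide, the acid catalysis and the oxidation of earlier steps. The forward reaction has to free three phenols under acid mild enough not to add them across the prenyl double bonds or to open ring C at O1–C2.

**14 to 13 to 12.** No skeletal bond is cut; only the oxidation level at C4 changes. The ketone of 14 is traced to the benzylic alcohol 13 and this to the benzylic methyl ether 12, because the ring-forming step delivers C4 as an ether. The forward steps must exchange the C4 methoxy group for hydroxyl without touching the aryl MOM ethers, then oxidise without enolising towards ring opening. The C4 configuration is irrelevant since it is destroyed.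

**12 to 8, 5 and 9.** The key disconnection cuts O1–C2 and C3–C4 of ring C.
- These two cuts follow the natural polarity: C4 is electrophilic (the formyl carbon of 8), C3 nucleophilic (the CH2 terminus of 5), C2 electrophilic (benzylic and para to the ring B oxygen) and O1 nucleophilic.
- They divide the molecule into two fragments of similar size, each carrying one prenyl group. Cutting C2–C3 or C4–C4a instead would leave one fragment carrying nearly everything.
- In 8 only the hydroxyl next to the prenyl group is free, so O1 can only be the oxygen beside C8 and the 8-prenyl pattern follows by construction.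
- The C4 methoxy group comes from 9.
- The forward reaction has to close ring C with the aryl group at C2 and with control of the absolute configuration, which only a chiral acid can supply.

**8 to 7 to 6 and 2.** The two MOM O–CH2 bonds are cut first, giving 7, then the aryl–CH2 bond of the prenyl group, giving 6 and 2. The two free ring positions of 6 are equivalent, so C-prenylation can give only one mono-prenyl isomer. The forward protection must leave free the one hydroxyl wedged between the prenyl and formyl groups.

**5 to 4 to 3 to 1 and 2.** The vinyl C=C bond is cut back to aldehyde 4, the MOM ether to phenol 3, and the aryl–prenyl bond to 1 and 2. In 1 the para position is blocked, so C-alkylation of the phenoxide can occur only ortho to oxygen.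

## Alternatives that were turned down

**Alternative 1: prenyl groups delivered from oxygen by sigmatropic shifts.**
- Disconnection: both aryl–CH2 bonds of the prenyl groups are cut and the groups are returned to oxygen. This gives the (2S)-flavanone A2 with a 5-O-prenyl ether, a 4'-O-(1,1-dimethylallyl) ether and a 7-O-acetate.
- Forward key step: heating A2 with a europium tris(β-diketonate) Lewis acid, EuL3, moves the 5-O-prenyl group to C6 by Claisen shift and on to C8 by Cope shift. The tertiary ether on ring B moves to C3' by one Claisen shift with allyl inversion. The product is A1, which needs one further deacetylation.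
- For: the skeleton and C2 come from a preformed (2S)-flavanone, so no asymmetric step is needed, and both C–C bonds form in one operation. On the stereocentre and on step count it is stronger than the chosen route.
- Against: three ring oxygens must be differentiated on the flavanone, including alkylation of the hydrogen-bonded O5 and construction of a tertiary allyl ether. The Cope leg can stop at C6 and leave the 6-(1,1-dimethylallyl) isomer. A 5-O-alkylated flavanone heated with a Lewis acid can open to the chalcone and lose C2. The route also depends on an enantiopure flavanone feedstock.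
- Comparison: the chosen route offers in its place regiochemistry that is fixed and checkable on small building blocks, no thermal Lewis-acid step on a finished flavanone, and independence from the optical purity of a natural flavanone.

**Alternative 2: ring C closed by carbene C–H insertion.**
- Disconnection: the C2–C3 bond, leading to the alpha-diazoketone A4, in which O1 carries the ring B benzyl group.
- Forward key step: a chiral dirhodium tetracarboxylate, Rh2(O2CR*)4, turns A4 into a rhodium carbene that inserts into a benzylic C–H bond of the O–CH2 group. This closes ring C and sets C2, giving A3.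
- For: ring C appears directly at the ketone oxidation level, so the two C4 adjustment steps of the chosen route are saved; on that point it is stronger. The C–H bond is doubly activated and the benzyl ether is easy to make.
- Against: the ether oxygen can attack the carbene to give an oxonium ylide, whose 1,2-benzyl shift leads to a benzofuranone and not to the flavanone. Carbenes with only an acyl acceptor are poorly discriminated by chiral dirhodium catalysts, so the enantioselectivity is no more secure than in the chosen route. The carbene can also cyclopropanate the prenyl alkenes or insert into their allylic C–H bonds. The diazoketone requires a hindered 2,6-dioxygenated benzoic acid and a longer linear sequence.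
- Comparison: the chosen route uses a stabilised carbocation, which distinguishes the styrene from the prenyl alkenes by cation stability, and it is convergent.

**Alternative 3: ring A built last by biomimetic Claisen condensation.**
- Disconnection: the C4a–C5 bond, unravelling ring A into a keto-ester chain on C8a of the (2S)-dihydropyranone A6.
- Forward key step: a mild base (an amidine or a magnesium alkoxide, Mg(OR)2) deprotonates C8. The dienolate attacks the ester through C4a to form C4a–C5, and enolisation aromatises ring A to give A5.
- For: ring A is born with its final pattern, so the prenyl group is on C8 by construction and ring A needs no protecting groups; here it is stronger than the chosen route. C2 could be set beforehand by an established catalytic asymmetric hetero-Diels–Alder reaction of aldehyde 4 with an oxygenated diene, which is also stronger than an unproven asymmetric step.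
- Against: A6 is a base-labile tricarbonyl compound. Base can expel O1 by beta-elimination and erase C2, O-cyclisation to pyrones competes, and the chain must be assembled by several enolate reactions on a sensitive vinylogous ester in a long linear sequence.
- Comparison: the chosen route is much shorter and convergent and keeps ring A aromatic throughout. Its price, the selective protection of ring A, is paid on a small aldehyde.

Key step: step 6

## Remarks on the chemistry (assumptions)

- The enantiomer of the phosphoric acid that gives the 2S adduct is meant; which one that is will be established on the first run.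
- The exocyclic double bond of 11 is drawn E; the ring closure is treated as stepwise, so this geometry does not decide the configuration of 12.

## Route

Step 1
Reactants: 1 4-hydroxybenzaldehyde; 2 prenyl bromide (1-bromo-3-methylbut-2-ene)
Product: 3 4-hydroxy-3-(3-methylbut-2-en-1-yl)benzaldehyde
Conditions: KOH (aq.), rt
Reagents that add atoms: none
Why: Phenoxide C-alkylation (ortho-prenylation): in water the phenoxide oxygen is shielded by hydrogen bonding, so the allylic bromide is attacked in part by the ortho carbon, the only ring position activated by the oxide in this para-substituted phenol. The neutral O-prenyl ether formed alongside is removed by extracting 3 into aqueous base.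

Step 2
Reactants: 3 4-hydroxy-3-(3-methylbut-2-en-1-yl)benzaldehyde
Product: 4 4-(methoxymethoxy)-3-(3-methylbut-2-en-1-yl)benzaldehyde
Conditions: MOMCl, i-Pr2NEt, CH2Cl2, 0 °C → rt
Reagents that add atoms: chloromethyl methyl ether, COCCl
Why: Williamson-type O-alkylation of the phenol (MOM protection); the aldehyde and the trisubstituted alkene are inert to these conditions.

Step 3
Reactants: 4 4-(methoxymethoxy)-3-(3-methylbut-2-en-1-yl)benzaldehyde
Product: 5 4-ethenyl-1-(methoxymethoxy)-2-(3-methylbut-2-en-1-yl)benzene (4-(methoxymethoxy)-3-prenylstyrene)
Conditions: Ph3PCH3Br, KOt-Bu, THF, 0 °C → rt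
Reagents that add atoms: methyltriphenylphosphonium bromide, C[P+](c1ccccc1)(c1ccccc1)c1ccccc1.[Br-]
Why: Wittig methylenation of an aryl aldehyde with a non-stabilised ylide; the MOM ether and the prenyl group tolerate the base.

Step 4
Reactants: 6 2,4,6-trihydroxybenzaldehyde; 2 prenyl bromide (1-bromo-3-methylbut-2-ene)
Product: 7 2,4,6-trihydroxy-3-(3-methylbut-2-en-1-yl)benzaldehyde
Conditions: DBU (1,8-diazabicyclo[5.4.0]undec-7-ene), THF, 0 °C → rt
Reagents that add atoms: none
Why: C-Alkylation of a phloroglucinol-type phenoxide: the ring carbons between two oxygens are strongly nucleophilic and the two free positions of 6 are equivalent, so only one mono-C-prenyl isomer can form. A slight deficit of 2 should limit double prenylation.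

Step 5
Reactants: 7 2,4,6-trihydroxy-3-(3-methylbut-2-en-1-yl)benzaldehyde
Product: 8 2-hydroxy-4,6-bis(methoxymethoxy)-3-(3-methylbut-2-en-1-yl)benzaldehyde
Conditions: MOMCl (2.1 equiv), i-Pr2NEt, CH2Cl2, 0 °C
Reagents that add atoms: chloromethyl methyl ether, COCCl
Why: Phenol O-alkylation (MOM protection) under steric and hydrogen-bond control: the 4-OH is the most acidic and unhindered, and the 6-OH is the more accessible of the two ortho hydroxyls. The 2-OH, wedged between the prenyl and formyl groups and chelated to the carbonyl, should stay free with two equivalents of reagent.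

Step 6
Reactants: 8 2-hydroxy-4,6-bis(methoxymethoxy)-3-(3-methylbut-2-en-1-yl)benzaldehyde; 9 trimethyl orthoformate; 5 4-ethenyl-1-(methoxymethoxy)-2-(3-methylbut-2-en-1-yl)benzene
Product: 12 (2S,4S)-4-methoxy-5,7-bis(methoxymethoxy)-2-[4-(methoxymethoxy)-3-(3-methylbut-2-en-1-yl)phenyl]-8-(3-methylbut-2-en-1-yl)chromane (2,4-cis), via dimethyl acetal 10 (not isolated), via methoxy ortho-quinone methide 11 (not isolated)
Conditions: 9 (1.5 equiv), 3,3'-bis(2,4,6-triisopropylphenyl)-1,1'-binaphthyl-2,2'-diyl hydrogen phosphate (10 mol %, enantiomer that gives the 2S adduct), toluene, rt; then 5 (2 equiv), −20 → 0 °C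
Reagents that add atoms: none
Why: Proposed new method: the acid first promotes acetal exchange between 8 and 9 to give 10, then ionises 10 to a methoxycarbenium ion that is the O-protonated form of ortho-quinone methide 11 and stays hydrogen-bonded through its phenolic OH to the chiral phosphate. The CH2 terminus of styrene 5 attacks the carbenium carbon (C4) to form C3–C4, and the resulting para-alkoxybenzyl cation at C2 is captured by the phenolic oxygen in a 6-exo-trig closure that forms O1–C2 and ring C, overall an asynchronous oxa-[4+2] cycloaddition. The closest known reactions are the achiral-acid three-component synthesis of 2,4-cis-4-alkoxy-2-arylchromans from salicylaldehydes, orthoformates and styrenes, and chiral phosphoric acid-controlled cycloadditions of ortho-quinone methides with styrenes; joining them on an alkoxy ortho-quinone methide is the new element. C4 is set by the face of the ion pair that the 3,3'-aryl groups of the catalyst leave open, so it is catalyst-controlled. C2 is set in the ring closure, where the aryl group should take the pseudo-equatorial position cis to the 4-methoxy group while the phosphate is still bound to the attacking oxygen, so it is relayed from C4 and reinforced by the catalyst. The step needs regioselectivity (aryl at C2), which the polarity of the styrene and the para oxygen of ring B secure, and chemoselectivity for the vinyl group over the prenyl alkenes, which the much more stabilised benzylic cation secures. It also needs the electron-rich ring A positions not to act as Friedel–Crafts nucleophiles, which the excess of 5 and the low temperature should ensure. Later epimerisation at C4 by re-ionisation would be harmless, because only C2 survives into the target.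

Step 7
Reactants: 12 (2S,4S)-4-methoxy-5,7-bis(methoxymethoxy)-2-[4-(methoxymethoxy)-3-(3-methylbut-2-en-1-yl)phenyl]-8-(3-methylbut-2-en-1-yl)chromane
Product: 13 (2S,4RS)-5,7-bis(methoxymethoxy)-2-[4-(methoxymethoxy)-3-(3-methylbut-2-en-1-yl)phenyl]-8-(3-methylbut-2-en-1-yl)chroman-4-ol (C4 epimers)
Conditions: pyridinium p-toluenesulfonate (0.2 equiv), THF/H2O 4:1, rt
Reagents that add atoms: water, O
Why: SN1 solvolysis of a benzylic ether: the C4 cation is stabilised by O1 and the two ring A ether oxygens, so it should ionise under acid far too weak to cleave aryl MOM ethers, and water in large excess captures it. C2 is not involved, and the C4 configuration does not matter because the next step removes it.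

Step 8
Reactants: 13 (2S,4RS)-5,7-bis(methoxymethoxy)-2-[4-(methoxymethoxy)-3-(3-methylbut-2-en-1-yl)phenyl]-8-(3-methylbut-2-en-1-yl)chroman-4-ol
Product: 14 (2S)-5,7-bis(methoxymethoxy)-2-[4-(methoxymethoxy)-3-(3-methylbut-2-en-1-yl)phenyl]-8-(3-methylbut-2-en-1-yl)chroman-4-one
Conditions: Dess–Martin periodinane, pyridine, CH2Cl2, 0 °C → rt
Reagents that add atoms: none
Why: Dess–Martin oxidation of a secondary benzylic alcohol to the aryl ketone under pyridine buffering; both C4 epimers converge on one ketone. The medium is neutral and non-basic, so the prenyl alkenes, the MOM ethers and C2 should be untouched.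

Step 9
Reactants: 14 (2S)-5,7-bis(methoxymethoxy)-2-[4-(methoxymethoxy)-3-(3-methylbut-2-en-1-yl)phenyl]-8-(3-methylbut-2-en-1-yl)chroman-4-one
Product: 15 euchrestaflavanone A, (2S)-5,7-dihydroxy-2-[4-hydroxy-3-(3-methylbut-2-en-1-yl)phenyl]-8-(3-methylbut-2-en-1-yl)chroman-4-one
Conditions: HCl (1.25 M in MeOH), THF, 40 °C
Reagents that add atoms: none
Why: Acid-catalysed acetal solvolysis (MOM removal) in methanol, which traps the methoxymethyl cation as dimethoxymethane. The temperature is kept low to avoid addition of the freed ortho phenols across the prenyl double bonds and acid-mediated opening of ring C.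

## Compound list

1 | 4-hydroxybenzaldehyde | O=Cc1ccc(O)cc1 | starting material
2 | prenyl bromide (1-bromo-3-methylbut-2-ene) | CC(C)=CCBr | starting material
3 | 4-hydroxy-3-(3-methylbut-2-en-1-yl)benzaldehyde | CC(C)=CCc1cc(C=O)ccc1O | intermediate
4 | 4-(methoxymethoxy)-3-(3-methylbut-2-en-1-yl)benzaldehyde | COCOc1ccc(C=O)cc1CC=C(C)C | intermediate
5 | 4-ethenyl-1-(methoxymethoxy)-2-(3-methylbut-2-en-1-yl)benzene | C=Cc1ccc(OCOC)c(CC=C(C)C)c1 | intermediate
6 | 2,4,6-trihydroxybenzaldehyde | O=Cc1c(O)cc(O)cc1O | starting material
7 | 2,4,6-trihydroxy-3-(3-methylbut-2-en-1-yl)benzaldehyde | O=Cc1c(O)cc(O)c(CC=C(C)C)c1O | intermediate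
8 | 2-hydroxy-4,6-bis(methoxymethoxy)-3-(3-methylbut-2-en-1-yl)benzaldehyde | O=Cc1c(OCOC)cc(OCOC)c(CC=C(C)C)c1O | intermediate
9 | trimethyl orthoformate | COC(OC)OC | starting material
10 | 2-(dimethoxymethyl)-3,5-bis(methoxymethoxy)-6-(3-methylbut-2-en-1-yl)phenol | COC(OC)c1c(OCOC)cc(OCOC)c(CC=C(C)C)c1O | intermediate (not isolated)
11 | (6E)-6-(methoxymethylidene)-3,5-bis(methoxymethoxy)-2-(3-methylbut-2-en-1-yl)cyclohexa-2,4-dien-1-one | CO/C=C1/C(=O)C(CC=C(C)C)=C(OCOC)C=C1OCOC | intermediate (not isolated)
12 | (2S,4S)-4-methoxy-5,7-bis(methoxymethoxy)-2-[4-(methoxymethoxy)-3-(3-methylbut-2-en-1-yl)phenyl]-8-(3-methylbut-2-en-1-yl)chromane | CO[C@H]1C[C@@H](c2ccc(OCOC)c(CC=C(C)C)c2)Oc2c(CC=C(C)C)c(OCOC)cc(OCOC)c21 | intermediate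
13 | (2S,4RS)-5,7-bis(methoxymethoxy)-2-[4-(methoxymethoxy)-3-(3-methylbut-2-en-1-yl)phenyl]-8-(3-methylbut-2-en-1-yl)chroman-4-ol, mixture of C4 epimers (C4 left open in the SMILES) | OC1C[C@@H](c2ccc(OCOC)c(CC=C(C)C)c2)Oc2c(CC=C(C)C)c(OCOC)cc(OCOC)c21 | intermediate
14 | (2S)-5,7-bis(methoxymethoxy)-2-[4-(methoxymethoxy)-3-(3-methylbut-2-en-1-yl)phenyl]-8-(3-methylbut-2-en-1-yl)chroman-4-one | CC(C)=CCc1cc([C@@H]2CC(=O)c3c(OCOC)cc(OCOC)c(CC=C(C)C)c3O2)ccc1OCOC | intermediate
15 | euchrestaflavanone A | CC(C)=CCc1cc([C@@H]2CC(=O)c3c(O)cc(O)c(CC=C(C)C)c3O2)ccc1O | target

## Step count and least certain steps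

Total: 9 steps. Longest linear sequence: 7 steps (steps 1, 2, 3, 6, 7, 8, 9, from 1 to 15); the ring A branch (steps 4 and 5) joins at step 6.

**Step 6 (key step).**
- Weak facial discrimination is the main risk: the carbenium ion is strongly stabilised by ring A and is held by the phosphate through a single hydrogen bond, so the ion pair may be loose.
- The relay from C4 to C2 fails if the ring closure is not diastereoselective.
- Acid-induced oligomerisation of the electron-rich styrene and Friedel–Crafts self-condensation through the ring A C–H between the two MOM ethers can consume material.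
- Slow ionisation with so weak an acid, or partial loss of MOM groups with a stronger one, are the remaining risks.
- Fallback (known chemistry): from 8, 9 and 5, an achiral acid (diphenyl phosphate, (PhO)2P(O)OH, 10 mol %, CH2Cl2, 0 °C) runs the established racemic three-component chroman synthesis. It should give the 2,4-cis adduct as the racemate, that is 12 together with its mirror image (2R,4R)-4-methoxy-5,7-bis(methoxymethoxy)-2-[4-(methoxymethoxy)-3-(3-methylbut-2-en-1-yl)phenyl]-8-(3-methylbut-2-en-1-yl)chromane F1. Preparative HPLC on a chiral stationary phase (amylose tris(3,5-dimethylphenylcarbamate), hexane/2-propanol) separates the two, and the route is rejoined at 12.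

**Step 5.**
- Protection may occur at the wrong ortho hydroxyl or go on to the tris-ether, because the two ortho hydroxyls differ only by the neighbouring prenyl group. Step 4 before it can also suffer from O-alkylation and double C-prenylation.
- Fallback: it sets out from 6, replaces steps 4 and 5, and returns at 8.
  - MOM protection of 6 (MOMCl, 2 equiv, i-Pr2NEt, CH2Cl2) gives 2-hydroxy-4,6-bis(methoxymethoxy)benzaldehyde F2. The two ortho hydroxyls of 6 are equivalent, so no regiochemical question arises.
  - Copper-catalysed O-alkylation with 2-methylbut-3-yn-2-yl trifluoroacetate (CuCl2 cat., DBU, MeCN, 0 °C) gives 2-[(2-methylbut-3-yn-2-yl)oxy]-4,6-bis(methoxymethoxy)benzaldehyde F3.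
  - Lindlar semihydrogenation (H2, Pd/CaCO3 poisoned with Pb(OAc)2, quinoline, EtOAc) gives 2-[(2-methylbut-3-en-2-yl)oxy]-4,6-bis(methoxymethoxy)benzaldehyde F4.
  - Aromatic Claisen rearrangement (toluene, 110 °C) transfers the allyl group with inversion to the only free ortho carbon and should give 8 as a single regioisomer.

**Step 7.**
- The C4 cation may eliminate to the flav-3-ene, alkylate ring A of a second molecule, or the acid may start to remove MOM groups.
- Fallback: from 12 directly to 14, leaving out 13 and step 8. DDQ (2,3-dichloro-5,6-dicyano-1,4-benzoquinone, 1.2 equiv) in CH2Cl2/pH 7 buffer at 0 °C abstracts hydride from the most electron-rich benzylic position, C4–H. Water adds to the resulting dialkoxy-stabilised cation and the hemiketal collapses to the ketone. The cation is too stabilised to alkylate arenes, and its elimination product is an enol ether that hydrolyses to the same ketone. No new compound is made (F0).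

**Step 9.**
- The freed phenols may add across the ortho prenyl double bonds (chroman formation), and acid may open ring C, with loss of C2 configuration or 6/8 scrambling.
- Fallback: from 14, Me3SiOTf and 2,2'-bipyridyl (CH2Cl2, 0 °C) convert the aryl MOM ethers under non-protic, buffered conditions into the silyl ethers. This gives (2S)-5,7-bis(trimethylsilyloxy)-2-[4-(trimethylsilyloxy)-3-(3-methylbut-2-en-1-yl)phenyl]-8-(3-methylbut-2-en-1-yl)chroman-4-one F5, which is hydrolysed by water on work-up to 15.

## Further compounds

F1 | step 6 | (2R,4R)-4-methoxy-5,7-bis(methoxymethoxy)-2-[4-(methoxymethoxy)-3-(3-methylbut-2-en-1-yl)phenyl]-8-(3-methylbut-2-en-1-yl)chromane | CO[C@@H]1C[C@H](c2ccc(OCOC)c(CC=C(C)C)c2)Oc2c(CC=C(C)C)c(OCOC)cc(OCOC)c21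
F2 | step 5 | 2-hydroxy-4,6-bis(methoxymethoxy)benzaldehyde | O=Cc1c(O)cc(OCOC)cc1OCOC
F3 | step 5 | 2-[(2-methylbut-3-yn-2-yl)oxy]-4,6-bis(methoxymethoxy)benzaldehyde | C#CC(C)(C)Oc1cc(OCOC)cc(OCOC)c1C=O
F4 | step 5 | 2-[(2-methylbut-3-en-2-yl)oxy]-4,6-bis(methoxymethoxy)benzaldehyde | C=CC(C)(C)Oc1cc(OCOC)cc(OCOC)c1C=O
F0 | step 7 | none | none
F5 | step 9 | (2S)-5,7-bis(trimethylsilyloxy)-2-[4-(trimethylsilyloxy)-3-(3-methylbut-2-en-1-yl)phenyl]-8-(3-methylbut-2-en-1-yl)chroman-4-one | CC(C)=CCc1cc([C@@H]2CC(=O)c3c(O[Si](C)(C)C)cc(O[Si](C)(C)C)c(CC=C(C)C)c3O2)ccc1O[Si](C)(C)C
A1 | alternative 1 | (2S)-7-O-acetyl euchrestaflavanone A | CC(C)=CCc1cc([C@@H]2CC(=O)c3c(O)cc(OC(C)=O)c(CC=C(C)C)c3O2)ccc1O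
A2 | alternative 1 | (2S)-7-acetoxy-5-(3-methylbut-2-en-1-yloxy)-2-[4-(2-methylbut-3-en-2-yloxy)phenyl]chroman-4-one | C=CC(C)(C)Oc1ccc([C@@H]2CC(=O)c3c(OCC=C(C)C)cc(OC(C)=O)cc3O2)cc1
A3 | alternative 2 | (2S)-5,7,4'-tris-O-(tert-butyldimethylsilyl) euchrestaflavanone A | CC(C)=CCc1cc([C@@H]2CC(=O)c3c(O[Si](C)(C)C(C)(C)C)cc(O[Si](C)(C)C(C)(C)C)c(CC=C(C)C)c3O2)ccc1O[Si](C)(C)C(C)(C)C
A4 | alternative 2 | 2-diazo-1-[2-{[4-(tert-butyldimethylsilyloxy)-3-(3-methylbut-2-en-1-yl)phenyl]methoxy}-4,6-bis(tert-butyldimethylsilyloxy)-3-(3-methylbut-2-en-1-yl)phenyl]ethan-1-one | [N-]=[N+]=CC(=O)c1c(O[Si](C)(C)C(C)(C)C)cc(O[Si](C)(C)C(C)(C)C)c(CC=C(C)C)c1OCc1ccc(O[Si](C)(C)C(C)(C)C)c(CC=C(C)C)c1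
A5 | alternative 3 | (2S)-4'-O-methoxymethyl euchrestaflavanone A | CC(C)=CCc1cc([C@@H]2CC(=O)c3c(O)cc(O)c(CC=C(C)C)c3O2)ccc1OCOC
A6 | alternative 3 | methyl 4-{(2S)-2-[4-(methoxymethoxy)-3-(3-methylbut-2-en-1-yl)phenyl]-4-oxo-3,4-dihydro-2H-pyran-6-yl}-7-methyl-3-oxooct-6-enoate (epimers at the chain carbon C4) | COC(=O)CC(=O)C(CC=C(C)C)C1=CC(=O)C[C@@H](c2ccc(OCOC)c(CC=C(C)C)c2)O1
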